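The plan cuts ring C of the flavanone across C2–C3 and O1–C8a. It exploits two features: C2 is the carbinol carbon of a β-aryloxy ketone (an aldol retron toward C3), and C8a of ring A sits ortho to the C4 ketone, so a fluoride there is open to SNAr. In one flask an aryl methyl ketone enol silane adds to 4-(benzyloxy)benzaldehyde under a chiral boron Lewis acid (sets 2S), then catalytic fluoride turns the silyl aldolate into an alkoxide that displaces the ring A fluoride, closing ring C with loss of Me3SiF. The precursor is an open 2-fluoroacetophenone enol silane carrying the preformed (3R,4S)-isoflavan.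

Key step: step 12

Remark 1: 2,6-dimethoxyphenol, 5-fluorobenzene-1,3-diol, 4-(benzyloxy)-2-hydroxybenzaldehyde and 4-(benzyloxy)benzaldehyde are taken as commercial.
Remark 2: the antipode named for each chiral catalyst (steps 8 and 12) is the one expected from the usual stereochemical models (Si-face attack on the aldehyde in step 12); should a model reaction show the opposite sense, the mirror-image catalyst is used.

Step 1
Reactants: 1 2,6-dimethoxyphenol
Product: 2 2-(benzyloxy)-1,3-dimethoxybenzene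
Conditions: BnBr, K2CO3, DMF, 50 °C
Reagents that add atoms: benzyl bromide, BrCc1ccccc1
Why: Williamson etherification of the phenol; benzyl is used on every phenol so that all protecting groups fall in one final hydrogenolysis.

Step 2
Reactants: 2 2-(benzyloxy)-1,3-dimethoxybenzene
Product: 3 3-(benzyloxy)-2,4-dimethoxybenzaldehyde
Conditions: POCl3, DMF, 80 °C; then H2O
Reagents that add atoms: N,N-dimethylformamide, CN(C)C=O; water, O
Why: Vilsmeier–Haack formylation goes para to one methoxy group and ortho to the other, the only activated type of position in a 1,2,3-trialkoxybenzene.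

Step 3
Reactants: 3 3-(benzyloxy)-2,4-dimethoxybenzaldehyde
Product: 4 2-(benzyloxy)-1,3-dimethoxy-4-(2-methoxyethenyl)benzene (E/Z mixture)
Conditions: Ph3P(CH2OMe)Cl, KOt-Bu, THF, 0 °C → rt
Reagents that add atoms: (methoxymethyl)triphenylphosphonium chloride, COC[P+](c1ccccc1)(c1ccccc1)c1ccccc1.[Cl-]
Why: Wittig methoxymethylenation homologates the aldehyde to the enol ether, whose double-bond geometry is of no consequence.

Step 4
Reactants: 4 2-(benzyloxy)-1,3-dimethoxy-4-(2-methoxyethenyl)benzene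
Product: 5 2-[3-(benzyloxy)-2,4-dimethoxyphenyl]acetaldehyde
Conditions: aq HCl (2 M), THF, 50 °C; used crude
Reagents that add atoms: water, O
Why: Acid-catalysed enol ether hydrolysis unmasks the arylacetaldehyde, which is used at once because it self-condenses on standing.

Step 5
Reactants: 6 5-fluorobenzene-1,3-diol
Product: 7 5-fluoro-2-iodobenzene-1,3-diol
Conditions: I2, NaHCO3, H2O, 0 °C → rt
Reagents that add atoms: iodine, II
Why: Electrophilic aromatic iodination of a resorcinol in aqueous bicarbonate goes to C2 between the two hydroxyls, and here the alternative C4/C6 positions are further deactivated by the ortho fluorine.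

Step 6
Reactants: 7 5-fluoro-2-iodobenzene-1,3-diol
Product: 8 1,3-bis(benzyloxy)-5-fluoro-2-iodobenzene
Conditions: BnBr, K2CO3, DMF, 50 °C
Reagents that add atoms: benzyl bromide, BrCc1ccccc1
Why: Double Williamson etherification; the iodine now marks unambiguously the ring A carbon between the two oxygens, para to fluorine.

Step 7
Reactants: 8 1,3-bis(benzyloxy)-5-fluoro-2-iodobenzene; 9 4-(benzyloxy)-2-hydroxybenzaldehyde
Product: 12 5-(benzyloxy)-2-{[2,6-bis(benzyloxy)-4-fluorophenyl](hydroxy)methyl}phenol (racemic), via aryl Grignard 10 (not isolated), via sodium phenoxide 11 (not isolated)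
Conditions: 8, i-PrMgCl·LiCl, THF, −10 °C → rt; 9, NaH, THF, 0 °C; combine, 0 °C → rt; H2O
Reagents that add atoms: none
Why: Iodine–magnesium exchange gives aryl Grignard 10, which adds to the aldehyde of phenoxide 11 (Grignard 1,2-addition); the new carbinol centre is racemic and is erased in step 8.

Step 8
Reactants: 12 5-(benzyloxy)-2-{[2,6-bis(benzyloxy)-4-fluorophenyl](hydroxy)methyl}phenol; 5 2-[3-(benzyloxy)-2,4-dimethoxyphenyl]acetaldehyde
Product: 15 (2R,3S)-2-[3-(benzyloxy)-2,4-dimethoxyphenyl]-3-[4-(benzyloxy)-2-hydroxyphenyl]-3-[2,6-bis(benzyloxy)-4-fluorophenyl]propan-1-ol, via ortho-quinone methide 13 (not isolated), via lactol 14 (not isolated)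
Conditions: (R)-2-[diphenyl(trimethylsilyloxy)methyl]pyrrolidine (20 mol %), PhCO2H (20 mol %), CH2Cl2, 0 °C → rt; then NaBH4, MeOH, 0 °C
Reagents that add atoms: none
Why: Organocatalytic Michael addition/hemiacetalisation (formal [4+2]): acid-promoted loss of water from 12 gives ortho-quinone methide 13, the enamine of 5 adds to its methide carbon with one face shielded by the diphenyl(silyloxy)methyl group (sets C3 as R), the syn-selective addition and closure to the trans-diequatorial lactol 14 set C4 as S, and NaBH4 reduces the lactol before C3 can epimerise.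

Step 9
Reactants: 15 the (2R,3S)-phenol–primary alcohol of step 8
Product: 16 (3R,4S)-7-(benzyloxy)-3-[3-(benzyloxy)-2,4-dimethoxyphenyl]-4-[2,6-bis(benzyloxy)-4-fluorophenyl]chromane
Conditions: PPh3, DIAD, THF, 0 °C → rt
Reagents that add atoms: none
Why: Intramolecular Mitsunobu etherification of the phenol with the primary alcohol closes the chroman ring without touching C3 or C4.

Step 10
Reactants: 16 (3R,4S)-4-[2,6-bis(benzyloxy)-4-fluorophenyl]isoflavan
Product: 18 1-{2,4-bis(benzyloxy)-3-[(3R,4S)-7-(benzyloxy)-3-[3-(benzyloxy)-2,4-dimethoxyphenyl]chroman-4-yl]-6-fluorophenyl}ethan-1-one, via aryllithium 17 (not isolated)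
Conditions: lithium 2,2,6,6-tetramethylpiperidide (from the amine and n-BuLi), THF, −78 °C; then MeC(O)N(OMe)Me, −78 → −30 °C; H2O
Reagents that add atoms: N-methoxy-N-methylacetamide, CC(=O)N(C)OC
Why: Deprotonative ortho-lithiation at the only aryl C–H flanked by fluorine and an alkoxy group (the two such positions give the same compound on rotation about the C4–aryl bond), then acylation of aryllithium 17 with the N-methoxy-N-methylamide, whose chelated tetrahedral adduct prevents double addition.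

Step 11
Reactants: 18 the 2-fluoroacetophenone of step 10
Product: 19 [(1-{2,4-bis(benzyloxy)-3-[(3R,4S)-7-(benzyloxy)-3-[3-(benzyloxy)-2,4-dimethoxyphenyl]chroman-4-yl]-6-fluorophenyl}ethenyl)oxy]trimethylsilane
Conditions: TMSOTf, Et3N, CH2Cl2, 0 °C; non-aqueous work-up
Reagents that add atoms: trimethylsilyl trifluoromethanesulfonate, C[Si](C)(C)OS(=O)(=O)C(F)(F)F
Why: Soft enolisation (silyl triflate and amine) of the methyl ketone gives the only possible enol silane.

Step 12
Reactants: 19 the enol silane of step 11; 20 4-(benzyloxy)benzaldehyde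
Product: 22 (2S)-5,7-bis(benzyloxy)-2-[4-(benzyloxy)phenyl]-6-[(3R,4S)-7-(benzyloxy)-3-[3-(benzyloxy)-2,4-dimethoxyphenyl]chroman-4-yl]chroman-4-one, via silyl aldolate 21 (not isolated)
Conditions: B-butyl-1,3,2-oxazaborolidin-5-one of N-tosyl-(R)-tryptophan (20 mol %), EtCN, −78 °C; then Bu4N[Ph3SiF2] (0.3 equiv), THF, −78 → 0 °C
Reagents that add atoms: none
Why: The boron Lewis acid binds aldehyde 20 and enol silane 19 adds through an open transition state to its Si face (Mukaiyama aldol), forming C2–C3 and, after silyl transfer, the (S)-silyl aldolate 21. Fluoride then cleaves the O–Si bond and the alkoxide attacks C8a, ortho to the C4 ketone, by addition–elimination (SNAr through a σ-adduct that is the C4 enolate); the expelled fluoride is taken up as Me3SiF and carries the chain. The closest known reactions are the catalytic asymmetric Mukaiyama aldol of aryl methyl ketone enol silanes and the oxa-SNAr closure of 2-fluoroaryl β-hydroxy ketones to chroman-4-ones. Ring C closes by a 6-endo-trig addition to the C8a=C4a bond followed by loss of fluoride. C2 is set by the catalyst (reagent control, the isoflavan centres being remote) and is untouched in the ring closure because the C2–O bond stays intact. The step needs facial selectivity at the aldehyde and a ring closure faster than retro-aldol or dehydration; the first rests on the catalyst, the second on the ortho carbonyl, the two alkoxy groups lying meta to C8a (no resonance deactivation), low temperature and a low standing alkoxide concentration.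

Step 13
Reactants: 22 the pentabenzyl flavanone of step 12
Product: 23 (2S)-5,7-dihydroxy-6-[(3R,4S)-7-hydroxy-3-(3-hydroxy-2,4-dimethoxyphenyl)chroman-4-yl]-2-(4-hydroxyphenyl)chroman-4-one (target)
Conditions: H2 (1 atm), Pd/C, EtOAc–MeOH, rt
Reagents that add atoms: none
Why: Hydrogenolysis of the five benzyl aryl ethers under neutral conditions at atmospheric pressure, under which the flavanone C2–O1 bond, the ketone and the three stereocentres are expected to remain untouched.

Compound list
1 | 2,6-dimethoxyphenol | COc1cccc(OC)c1O | starting material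
2 | 2-(benzyloxy)-1,3-dimethoxybenzene | COc1cccc(OC)c1OCc1ccccc1 | intermediate
3 | 3-(benzyloxy)-2,4-dimethoxybenzaldehyde | COc1ccc(C=O)c(OC)c1OCc1ccccc1 | intermediate
4 | 2-(benzyloxy)-1,3-dimethoxy-4-(2-methoxyethenyl)benzene (E/Z mixture) | COC=Cc1ccc(OC)c(OCc2ccccc2)c1OC | intermediate
5 | 2-[3-(benzyloxy)-2,4-dimethoxyphenyl]acetaldehyde | O=CCc1ccc(OC)c(OCc2ccccc2)c1OC | intermediate
6 | 5-fluorobenzene-1,3-diol | Oc1cc(O)cc(F)c1 | starting material
7 | 5-fluoro-2-iodobenzene-1,3-diol | Oc1cc(F)cc(O)c1I | intermediate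
8 | 1,3-bis(benzyloxy)-5-fluoro-2-iodobenzene | Fc1cc(OCc2ccccc2)c(I)c(OCc2ccccc2)c1 | intermediate
9 | 4-(benzyloxy)-2-hydroxybenzaldehyde | O=Cc1ccc(OCc2ccccc2)cc1O | starting material
10 | [2,6-bis(benzyloxy)-4-fluorophenyl]magnesium chloride | Fc1cc(OCc2ccccc2)c([Mg]Cl)c(OCc2ccccc2)c1 | intermediate (not isolated)
11 | sodium 5-(benzyloxy)-2-formylphenolate | [Na+].[O-]c1cc(OCc2ccccc2)ccc1C=O | intermediate (not isolated)
12 | 5-(benzyloxy)-2-{[2,6-bis(benzyloxy)-4-fluorophenyl](hydroxy)methyl}phenol (racemic) | OC(c1ccc(OCc2ccccc2)cc1O)c1c(OCc2ccccc2)cc(F)cc1OCc1ccccc1 | intermediate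
13 | 3-(benzyloxy)-6-{[2,6-bis(benzyloxy)-4-fluorophenyl]methylidene}cyclohexa-2,4-dien-1-one | O=C1C=C(OCc2ccccc2)C=CC1=Cc1c(OCc2ccccc2)cc(F)cc1OCc1ccccc1 | intermediate (not isolated)
14 | (3R,4S)-7-(benzyloxy)-3-[3-(benzyloxy)-2,4-dimethoxyphenyl]-4-[2,6-bis(benzyloxy)-4-fluorophenyl]chroman-2-ol (both C2 anomers) | COc1ccc([C@@H]2C(O)Oc3cc(OCc4ccccc4)ccc3[C@H]2c2c(OCc3ccccc3)cc(F)cc2OCc2ccccc2)c(OC)c1OCc1ccccc1 | intermediate (not isolated)
15 | (2R,3S)-2-[3-(benzyloxy)-2,4-dimethoxyphenyl]-3-[4-(benzyloxy)-2-hydroxyphenyl]-3-[2,6-bis(benzyloxy)-4-fluorophenyl]propan-1-ol | COc1ccc([C@H](CO)[C@@H](c2ccc(OCc3ccccc3)cc2O)c2c(OCc3ccccc3)cc(F)cc2OCc2ccccc2)c(OC)c1OCc1ccccc1 | intermediate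
16 | (3R,4S)-7-(benzyloxy)-3-[3-(benzyloxy)-2,4-dimethoxyphenyl]-4-[2,6-bis(benzyloxy)-4-fluorophenyl]chromane | COc1ccc([C@@H]2COc3cc(OCc4ccccc4)ccc3[C@H]2c2c(OCc3ccccc3)cc(F)cc2OCc2ccccc2)c(OC)c1OCc1ccccc1 | intermediate
17 | {2,4-bis(benzyloxy)-3-[(3R,4S)-7-(benzyloxy)-3-[3-(benzyloxy)-2,4-dimethoxyphenyl]chroman-4-yl]-6-fluorophenyl}lithium | COc1ccc([C@@H]2COc3cc(OCc4ccccc4)ccc3[C@H]2c2c(OCc3ccccc3)cc(F)c([Li])c2OCc2ccccc2)c(OC)c1OCc1ccccc1 | intermediate (not isolated)
18 | 1-{2,4-bis(benzyloxy)-3-[(3R,4S)-7-(benzyloxy)-3-[3-(benzyloxy)-2,4-dimethoxyphenyl]chroman-4-yl]-6-fluorophenyl}ethan-1-one | COc1ccc([C@@H]2COc3cc(OCc4ccccc4)ccc3[C@H]2c2c(OCc3ccccc3)cc(F)c(C(C)=O)c2OCc2ccccc2)c(OC)c1OCc1ccccc1 | intermediate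
19 | [(1-{2,4-bis(benzyloxy)-3-[(3R,4S)-7-(benzyloxy)-3-[3-(benzyloxy)-2,4-dimethoxyphenyl]chroman-4-yl]-6-fluorophenyl}ethenyl)oxy]trimethylsilane | COc1ccc([C@@H]2COc3cc(OCc4ccccc4)ccc3[C@H]2c2c(OCc3ccccc3)cc(F)c(C(=C)O[Si](C)(C)C)c2OCc2ccccc2)c(OC)c1OCc1ccccc1 | intermediate
20 | 4-(benzyloxy)benzaldehyde | O=Cc1ccc(OCc2ccccc2)cc1 | starting material
21 | (3S)-1-{2,4-bis(benzyloxy)-3-[(3R,4S)-7-(benzyloxy)-3-[3-(benzyloxy)-2,4-dimethoxyphenyl]chroman-4-yl]-6-fluorophenyl}-3-[4-(benzyloxy)phenyl]-3-[(trimethylsilyl)oxy]propan-1-one | COc1ccc([C@@H]2COc3cc(OCc4ccccc4)ccc3[C@H]2c2c(OCc3ccccc3)cc(F)c(c2OCc2ccccc2)C(=O)C[C@@H](c2ccc(OCc4ccccc4)cc2)O[Si](C)(C)C)c(OC)c1OCc1ccccc1 | intermediate (not isolated)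
22 | (2S)-5,7-bis(benzyloxy)-2-[4-(benzyloxy)phenyl]-6-[(3R,4S)-7-(benzyloxy)-3-[3-(benzyloxy)-2,4-dimethoxyphenyl]chroman-4-yl]chroman-4-one | COc1ccc([C@@H]2COc3cc(OCc4ccccc4)ccc3[C@H]2c2c(OCc3ccccc3)cc3c(c2OCc2ccccc2)C(=O)C[C@@H](c2ccc(OCc4ccccc4)cc2)O3)c(OC)c1OCc1ccccc1 | intermediate
23 | (2S)-5,7-dihydroxy-6-[(3R,4S)-7-hydroxy-3-(3-hydroxy-2,4-dimethoxyphenyl)chroman-4-yl]-2-(4-hydroxyphenyl)chroman-4-one | COc1ccc([C@@H]2COc3cc(O)ccc3[C@H]2c2c(O)cc3c(c2O)C(=O)C[C@@H](c2ccc(O)cc2)O3)c(OC)c1O | target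

Total step count: 13. Longest linear sequence: 10 steps (steps 1–4 and 8–13, from 2,6-dimethoxyphenol).

Steps most likely to fail

Step 12. The alkoxide set free by fluoride may undergo retro-aldol cleavage (eroding the configuration at C2) or dehydration to the chalcone before it closes the ring, and the facial selectivity of the aldol with this hindered enol silane may be only moderate. The fallback sets out from 18 and returns at 22, and sets C2 by hydrogenation instead of by an aldol. The lithium enolate of 18 (LiHMDS, THF, −78 °C) is acylated with 4-(benzyloxy)benzoyl chloride in a Claisen-type condensation to the 1,3-diketone F1. K2CO3 in DMF at 80 °C then closes ring C by SNAr of the enolate oxygen at C8a, giving the flavone F2. Asymmetric hydrogenation of F2 with Ru(cod)(2-methylallyl)2 and a chiral N-heterocyclic carbene ligand (antipode chosen on a model) under H2 should give the cis-(2S,4S)-flavan-4-ol F3. Dess–Martin oxidation of the C4 alcohol returns the route at 22.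

Step 8. The hindered, strongly stabilised quinone methide may react sluggishly with the enamine while the arylacetaldehyde self-condenses, and facial control at C4 may be poor. The fallback sets out from 12 and returns at 16 (skipping 15), using Brønsted-acid control of the quinone methide instead of enamine control. Compound 12 and enol ether 4 (already on the route) are combined under 3,3′-bis(2,4,6-triisopropylphenyl)-BINOL phosphoric acid (antipode chosen on a model) in CH2Cl2. The ion-paired quinone methide 13 should undergo an inverse-demand hetero-Diels–Alder reaction to the 3,4-trans 2-methoxychroman acetal F4. Et3SiH and BF3·OEt2 at −78 °C remove the anomeric methoxy group and return the route at 16.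

Step 10. Proton transfer from the acetamide to the hindered aryllithium may return 16 instead of the ketone, and loss of LiF to an aryne threatens on warming. The fallback sets out from aryllithium 17 (made from 16 as in step 10) and returns at 18, replacing acyl substitution by carbonyl addition and oxidation. Aryllithium 17 is quenched at −78 °C with acetaldehyde to give the secondary benzylic alcohol F5 (both carbinol epimers). Dess–Martin oxidation of F5 gives 18.

Further compounds
F1 | step 12 | 1-{2,4-bis(benzyloxy)-3-[(3R,4S)-7-(benzyloxy)-3-[3-(benzyloxy)-2,4-dimethoxyphenyl]chroman-4-yl]-6-fluorophenyl}-3-[4-(benzyloxy)phenyl]propane-1,3-dione | COc1ccc([C@@H]2COc3cc(OCc4ccccc4)ccc3[C@H]2c2c(OCc3ccccc3)cc(F)c(c2OCc2ccccc2)C(=O)CC(=O)c2ccc(OCc4ccccc4)cc2)c(OC)c1OCc1ccccc1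
F2 | step 12 | 5,7-bis(benzyloxy)-2-[4-(benzyloxy)phenyl]-6-[(3R,4S)-7-(benzyloxy)-3-[3-(benzyloxy)-2,4-dimethoxyphenyl]chroman-4-yl]-4H-chromen-4-one | COc1ccc([C@@H]2COc3cc(OCc4ccccc4)ccc3[C@H]2c2c(OCc3ccccc3)cc3c(c2OCc2ccccc2)C(=O)C=C(c2ccc(OCc4ccccc4)cc2)O3)c(OC)c1OCc1ccccc1
F3 | step 12 | (2S,4S)-5,7-bis(benzyloxy)-2-[4-(benzyloxy)phenyl]-6-[(3R,4S)-7-(benzyloxy)-3-[3-(benzyloxy)-2,4-dimethoxyphenyl]chroman-4-yl]chroman-4-ol | COc1ccc([C@@H]2COc3cc(OCc4ccccc4)ccc3[C@H]2c2c(OCc3ccccc3)cc3c(c2OCc2ccccc2)[C@@H](O)C[C@@H](c2ccc(OCc4ccccc4)cc2)O3)c(OC)c1OCc1ccccc1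
F4 | step 8 | (3R,4S)-7-(benzyloxy)-3-[3-(benzyloxy)-2,4-dimethoxyphenyl]-4-[2,6-bis(benzyloxy)-4-fluorophenyl]-2-methoxychromane (both C2 anomers) | COc1ccc([C@@H]2C(OC)Oc3cc(OCc4ccccc4)ccc3[C@H]2c2c(OCc3ccccc3)cc(F)cc2OCc2ccccc2)c(OC)c1OCc1ccccc1
F5 | step 10 | 1-{2,4-bis(benzyloxy)-3-[(3R,4S)-7-(benzyloxy)-3-[3-(benzyloxy)-2,4-dimethoxyphenyl]chroman-4-yl]-6-fluorophenyl}ethan-1-ol (both carbinol epimers) | COc1ccc([C@@H]2COc3cc(OCc4ccccc4)ccc3[C@H]2c2c(OCc3ccccc3)cc(F)c(C(C)O)c2OCc2ccccc2)c(OC)c1OCc1ccccc1
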